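**Retrosynthetic overview**

1. The target comes from its tetra-MOM ether, and that from a triene ketone by a one-pot ruthenium metathesis cascade: ring-closing metathesis forms C3=C4 of the pyran (ring C), then cross-metathesis with 2-methylbut-2-ene turns the ring A allyl group into the prenyl group.
2. Enabling feature: O1 and C4a are ortho neighbours on ring B, so a 1,1-dimethylallyl group on O1 and a vinyl group on C4a are held for six-ring closure; quaternary C2 (gem-dimethyl) assists closure, and both olefins of the target (cis C3=C4 next to C2, and the trisubstituted prenyl bond) are inert to the catalyst once formed.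
3. The triene ketone is cut at the most hindered bond, C8–C(=O): a ring B aryllithium (bromine–lithium exchange) adds to a ring A aldehyde, then the carbinol is oxidised.
4. The ring B bromide comes from 2,4,6-trihydroxybenzaldehyde (chelation-controlled bis-MOM protection, bromination ortho to the free OH, Wittig methylenation, Pd-catalysed O-(1,1-dimethylallyl)ation); the ring A aldehyde comes from 3,5-dihydroxybenzaldehyde (MOM protection, bromination, Stille allylation).
5. Ring order: rings A and B are purchased benzene rings; ring C is the only ring made, last, in the key step.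

Key step: step 11

Remark: the target has no stereocentre and rotation about the aryl–carbonyl bonds is taken to be fast, so no configuration has to be controlled; the one stereocentre on the way, a diaryl carbinol, is formed racemic and erased by oxidation.

**Route**

Step 1
Reactants: 1 3,5-dihydroxybenzaldehyde
Product: 2 3,5-bis(methoxymethoxy)benzaldehyde
Conditions: MOMCl (2.5 equiv), i-Pr2NEt (3 equiv), CH2Cl2, 0 °C to rt
Reagents that add atoms: chloromethyl methyl ether (MOMCl), COCCl
Why: O-alkylation of phenols (MOM ether formation), in which both hydroxyls are unhindered and not hydrogen-bonded, so the amine base and the reactive chloromethyl ether should cap both.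

Step 2
Reactants: 2 3,5-bis(methoxymethoxy)benzaldehyde
Product: 3 2-bromo-3,5-bis(methoxymethoxy)benzaldehyde
Conditions: NBS (1.05 equiv), MeCN, 0 °C to rt
Reagents that add atoms: N-bromosuccinimide (NBS), O=C1CCC(=O)N1Br
Why: Electrophilic aromatic bromination, in which C2 (ortho to one MOM ether and para to the other) is less shielded than C4 between the two ethers, the outcome expected from the analogous dimethyl ether.

Step 3
Reactants: 3 2-bromo-3,5-bis(methoxymethoxy)benzaldehyde
Product: 4 3,5-bis(methoxymethoxy)-2-(prop-2-en-1-yl)benzaldehyde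
Conditions: allylSnBu3 (1.2 equiv), Pd(PPh3)4 (5 mol%), toluene, 100 °C
Reagents that add atoms: allyltributylstannane, C=CC[Sn](CCCC)(CCCC)CCCC
Why: Stille cross-coupling, in which oxidative addition of zerovalent palladium into the aldehyde-activated C–Br bond, allyl transfer from tin and reductive elimination should give the allylarene without touching the aldehyde or the acetals.

Step 4
Reactants: 5 2,4,6-trihydroxybenzaldehyde
Product: 6 2-hydroxy-4,6-bis(methoxymethoxy)benzaldehyde
Conditions: MOMCl (2.1 equiv), i-Pr2NEt (2.5 equiv), CH2Cl2, 0 °C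
Reagents that add atoms: chloromethyl methyl ether (MOMCl), COCCl
Why: Chelation-controlled selective MOM protection, in which the para hydroxyl and one of the two equivalent ortho hydroxyls are alkylated while the remaining ortho hydroxyl is held in a hydrogen bond to the formyl oxygen and should stay free.

Step 5
Reactants: 6 2-hydroxy-4,6-bis(methoxymethoxy)benzaldehyde
Product: 7 3-bromo-2-hydroxy-4,6-bis(methoxymethoxy)benzaldehyde
Conditions: NBS (1.0 equiv), CH2Cl2, −20 °C to 0 °C
Reagents that add atoms: N-bromosuccinimide (NBS), O=C1CCC(=O)N1Br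
Why: Electrophilic bromination of a phenol, in which C3 (ortho to the free hydroxyl, flanked by OH and one MOM ether) should be attacked in preference to C5 shielded by two MOM ethers, in line with the known ortho-halogenation of 2-hydroxy-4,6-dialkoxyaryl carbonyl compounds.

Step 6
Reactants: 7 3-bromo-2-hydroxy-4,6-bis(methoxymethoxy)benzaldehyde
Product: 8 2-bromo-6-ethenyl-3,5-bis(methoxymethoxy)phenol
Conditions: Ph3PCH3Br (3 equiv), KOt-Bu (3 equiv), THF, 0 °C to rt; aq NH4Cl
Reagents that add atoms: methyltriphenylphosphonium bromide, C[P+](c1ccccc1)(c1ccccc1)c1ccccc1.[Br-]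
Why: Wittig methylenation, in which excess non-stabilised ylide tolerates the phenoxide formed first and converts the aldehyde into the vinyl group, the phenol returning on work-up.

Step 7
Reactants: 9 2-methylbut-3-en-2-ol
Product: 11 methyl 2-methylbut-3-en-2-yl carbonate, via lithium 2-methylbut-3-en-2-olate 10 (not isolated)
Conditions: n-BuLi (1.05 equiv), THF, −78 °C; then ClCO2Me (1.1 equiv), −78 °C to rt
Reagents that add atoms: methyl chloroformate, COC(=O)Cl
Why: Alkoxide acylation (carbonate formation), in which prior deprotonation makes the hindered tertiary alcohol nucleophilic enough to be captured cleanly by the chloroformate.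

Step 8
Reactants: 8 2-bromo-6-ethenyl-3,5-bis(methoxymethoxy)phenol; 11 methyl 2-methylbut-3-en-2-yl carbonate
Product: 12 1-bromo-3-ethenyl-4,6-bis(methoxymethoxy)-2-[(2-methylbut-3-en-2-yl)oxy]benzene
Conditions: 11 (1.5 equiv), Pd(PPh3)4 (5 mol%), THF, 0 °C to rt
Reagents that add atoms: none
Why: Decarboxylative Tsuji–Trost O-allylation, in which zerovalent palladium ionises the tertiary carbonate to a 1,1-dimethyl-π-allyl complex, CO2 and methoxide, and the phenoxide so formed should attack the more substituted allyl terminus under kinetic control to give the tertiary aryl ether, the electron-rich hindered C–Br bond being inert at this temperature.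

Step 9
Reactants: 12 1-bromo-3-ethenyl-4,6-bis(methoxymethoxy)-2-[(2-methylbut-3-en-2-yl)oxy]benzene; 4 3,5-bis(methoxymethoxy)-2-(prop-2-en-1-yl)benzaldehyde
Product: 14 racemic [3,5-bis(methoxymethoxy)-2-(prop-2-en-1-yl)phenyl]{3-ethenyl-4,6-bis(methoxymethoxy)-2-[(2-methylbut-3-en-2-yl)oxy]phenyl}methanol, via aryllithium 13 (not isolated)
Conditions: n-BuLi (1.05 equiv), THF, −78 °C, 10 min; then 4, −78 °C to −40 °C; H2O
Reagents that add atoms: none
Why: Bromine–lithium exchange followed by 1,2-addition of the aryllithium to the aldehyde, in which exchange at a bromide flanked by two alkoxy groups should outrun addition of butyllithium to the hindered styrene, and the carbinol stereocentre is formed without control as a racemate that step 10 erases.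

Step 10
Reactants: 14 racemic [3,5-bis(methoxymethoxy)-2-(prop-2-en-1-yl)phenyl]{3-ethenyl-4,6-bis(methoxymethoxy)-2-[(2-methylbut-3-en-2-yl)oxy]phenyl}methanol
Product: 15 [3,5-bis(methoxymethoxy)-2-(prop-2-en-1-yl)phenyl]{3-ethenyl-4,6-bis(methoxymethoxy)-2-[(2-methylbut-3-en-2-yl)oxy]phenyl}methanone
Conditions: DMP (1.5 equiv), CH2Cl2, 0 °C to rt
Reagents that add atoms: none
Why: Dess–Martin oxidation, in which the hypervalent iodine reagent should convert the hindered diaryl carbinol into the diaryl ketone under near-neutral conditions that spare the three terminal olefins, the tertiary allyl ether and the acetals.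

Step 11
Reactants: 15 [3,5-bis(methoxymethoxy)-2-(prop-2-en-1-yl)phenyl]{3-ethenyl-4,6-bis(methoxymethoxy)-2-[(2-methylbut-3-en-2-yl)oxy]phenyl}methanone
Product: 17 [5,7-bis(methoxymethoxy)-2,2-dimethyl-2H-chromen-8-yl][3,5-bis(methoxymethoxy)-2-(3-methylbut-2-en-1-yl)phenyl]methanone, via allyl chromenyl ketone 16 (not isolated)
Conditions: second-generation Grubbs catalyst RuCl2(=CHPh)(PCy3)(H2IMes) (5 mol%), CH2Cl2 (0.005 M), 40 °C; then 2-methylbut-2-ene (50 equiv), sealed vessel, 40 °C
Reagents that add atoms: 2-methylbut-2-ene, CC=C(C)C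
Why: The ruthenium alkylidene loads onto the ring B vinyl group to give an ortho-alkoxy-stabilised benzylidene that undergoes intramolecular [2+2] cycloaddition and cycloreversion with the terminal olefin of the O1-bound 1,1-dimethylallyl group, forming C3=C4 and releasing ethene via Ru=CH2, after which the same catalyst exchanges the terminal CH2 of the ring A allyl group for the isopropylidene unit of 2-methylbut-2-ene, releasing propene. The closest known reaction types are ring-closing olefin metathesis of 2-vinylaryl allyl ethers to 2H-chromenes and cross-metathesis of allylarenes with 2-methylbut-2-ene to prenylarenes, here run in one pot on one catalyst charge. Ring C closes as a six-membered ring by diene ring-closing metathesis between two monosubstituted olefins held 1,6 on the arene, the gem-dimethyl group at C2 favouring the reactive conformer. No stereocentre is formed, and the C3=C4 bond is necessarily cis within the six-membered ring. The step needs closure to outrun intermolecular metathesis and needs chemoselection among three terminal olefins: high dilution and delayed addition of 2-methylbut-2-ene secure the order of events, the neopentyl-type 1,1-dimethylallyl olefin does not homodimerise, any allyl homodimer formed in the first stage is cleaved productively by the excess trisubstituted olefin, and macrocyclic closures through the ring A allyl group (nine- or ten-membered, strained across the diaryl ketone) cannot compete. Both product olefins (the shielded cis C3=C4 bond next to quaternary C2 and the trisubstituted prenyl bond) are poor metathesis substrates, so the cascade should stop at 17.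

Step 12
Reactants: 17 [5,7-bis(methoxymethoxy)-2,2-dimethyl-2H-chromen-8-yl][3,5-bis(methoxymethoxy)-2-(3-methylbut-2-en-1-yl)phenyl]methanone
Product: 18 [3,5-dihydroxy-2-(3-methylbut-2-en-1-yl)phenyl](5,7-dihydroxy-2,2-dimethyl-2H-chromen-8-yl)methanone (CNP0076744.0)
Conditions: 3 M aq HCl, MeOH, 40 °C
Reagents that add atoms: none
Why: Acid-catalysed acetal cleavage (MOM removal by transacetalisation to methanol), in which dilute acid at mild temperature should free the four phenols while the 2,2-dimethylchromene and the ortho-prenylphenol, which need stronger acid to hydrate or cyclise, persist.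

**Compound list**

1 | 3,5-dihydroxybenzaldehyde | O=Cc1cc(O)cc(O)c1 | starting material
2 | 3,5-bis(methoxymethoxy)benzaldehyde | COCOc1cc(C=O)cc(OCOC)c1 | intermediate
3 | 2-bromo-3,5-bis(methoxymethoxy)benzaldehyde | COCOc1cc(C=O)c(Br)c(OCOC)c1 | intermediate
4 | 3,5-bis(methoxymethoxy)-2-(prop-2-en-1-yl)benzaldehyde | COCOc1cc(C=O)c(CC=C)c(OCOC)c1 | intermediate
5 | 2,4,6-trihydroxybenzaldehyde | O=Cc1c(O)cc(O)cc1O | starting material
6 | 2-hydroxy-4,6-bis(methoxymethoxy)benzaldehyde | COCOc1cc(O)c(C=O)c(OCOC)c1 | intermediate
7 | 3-bromo-2-hydroxy-4,6-bis(methoxymethoxy)benzaldehyde | COCOc1cc(OCOC)c(C=O)c(O)c1Br | intermediate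
8 | 2-bromo-6-ethenyl-3,5-bis(methoxymethoxy)phenol | COCOc1cc(OCOC)c(C=C)c(O)c1Br | intermediate
9 | 2-methylbut-3-en-2-ol | CC(C)(O)C=C | starting material
10 | lithium 2-methylbut-3-en-2-olate | [Li]OC(C)(C)C=C | intermediate
11 | methyl 2-methylbut-3-en-2-yl carbonate | COC(=O)OC(C)(C)C=C | intermediate
12 | 1-bromo-3-ethenyl-4,6-bis(methoxymethoxy)-2-[(2-methylbut-3-en-2-yl)oxy]benzene | COCOc1cc(OCOC)c(C=C)c(OC(C)(C)C=C)c1Br | intermediate
13 | {3-ethenyl-4,6-bis(methoxymethoxy)-2-[(2-methylbut-3-en-2-yl)oxy]phenyl}lithium | COCOc1cc(OCOC)c(C=C)c(OC(C)(C)C=C)c1[Li] | intermediate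
14 | racemic [3,5-bis(methoxymethoxy)-2-(prop-2-en-1-yl)phenyl]{3-ethenyl-4,6-bis(methoxymethoxy)-2-[(2-methylbut-3-en-2-yl)oxy]phenyl}methanol | COCOc1cc(OCOC)c(C=C)c(OC(C)(C)C=C)c1C(O)c1cc(OCOC)cc(OCOC)c1CC=C | intermediate
15 | [3,5-bis(methoxymethoxy)-2-(prop-2-en-1-yl)phenyl]{3-ethenyl-4,6-bis(methoxymethoxy)-2-[(2-methylbut-3-en-2-yl)oxy]phenyl}methanone | COCOc1cc(OCOC)c(C=C)c(OC(C)(C)C=C)c1C(=O)c1cc(OCOC)cc(OCOC)c1CC=C | intermediate
16 | [5,7-bis(methoxymethoxy)-2,2-dimethyl-2H-chromen-8-yl][3,5-bis(methoxymethoxy)-2-(prop-2-en-1-yl)phenyl]methanone | COCOc1cc(OCOC)c2C=CC(C)(C)Oc2c1C(=O)c1cc(OCOC)cc(OCOC)c1CC=C | intermediate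
17 | [5,7-bis(methoxymethoxy)-2,2-dimethyl-2H-chromen-8-yl][3,5-bis(methoxymethoxy)-2-(3-methylbut-2-en-1-yl)phenyl]methanone | COCOc1cc(OCOC)c2C=CC(C)(C)Oc2c1C(=O)c1cc(OCOC)cc(OCOC)c1CC=C(C)C | intermediate
18 | [3,5-dihydroxy-2-(3-methylbut-2-en-1-yl)phenyl](5,7-dihydroxy-2,2-dimethyl-2H-chromen-8-yl)methanone (no stereocentre) | CC(C)=CCc1c(O)cc(O)cc1C(=O)c1c(O)cc(O)c2c1OC(C)(C)C=C2 | target

**Step count and risks**

Total step count: 12. Longest linear sequence: 8 steps (steps 4, 5, 6, 8, 9, 10, 11 and 12, from 2,4,6-trihydroxybenzaldehyde 5).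

Steps most likely to fail:

Step 11 (key step). The two metathesis events may interfere: the trisubstituted olefin partner may cross-metathesise with the ring B vinyl group before ring closure, or ruthenium hydride species may move the allyl double bond into conjugation, so that closure and chain extension erode each other. The fallback decouples them by installing the prenyl group at the fragment stage. It sets out from 4: cross-metathesis with 2-methylbut-2-ene (second-generation Grubbs catalyst RuCl2(=CHPh)(PCy3)(H2IMes), CH2Cl2, 40 °C) should give 3,5-bis(methoxymethoxy)-2-(3-methylbut-2-en-1-yl)benzaldehyde F1. Aryllithium 13, generated from 12 as in step 9, should add to it to give racemic [3,5-bis(methoxymethoxy)-2-(3-methylbut-2-en-1-yl)phenyl]{3-ethenyl-4,6-bis(methoxymethoxy)-2-[(2-methylbut-3-en-2-yl)oxy]phenyl}methanol F2. Dess–Martin oxidation should give [3,5-bis(methoxymethoxy)-2-(3-methylbut-2-en-1-yl)phenyl]{3-ethenyl-4,6-bis(methoxymethoxy)-2-[(2-methylbut-3-en-2-yl)oxy]phenyl}methanone F3. A plain ring-closing metathesis (same catalyst, CH2Cl2, 0.005 M, 40 °C) then closes ring C at C3=C4 and comes back to the route at 17.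

Step 8. The phenoxide may attack the less hindered terminus of the π-allyl complex, or the tertiary ether may re-ionise on palladium, so that the linear prenyl ether accumulates. The fallback builds the tertiary ether at the alkyne oxidation level before the vinyl group exists. It sets out from 7: copper-catalysed propargylation (3-chloro-3-methylbut-1-yne, CuCl2·2H2O (1 mol%), DBU, MeCN, 0 °C) should give 3-bromo-4,6-bis(methoxymethoxy)-2-[(2-methylbut-3-yn-2-yl)oxy]benzaldehyde F4. Semi-hydrogenation (H2, Pd/CaCO3 poisoned with Pb(OAc)2, quinoline, EtOAc) should give 3-bromo-4,6-bis(methoxymethoxy)-2-[(2-methylbut-3-en-2-yl)oxy]benzaldehyde F5. Wittig methylenation (Ph3PCH3Br, KOt-Bu, THF) then comes back to the route at 12; this order also spares the Wittig reaction the phenoxide.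

Step 5. Bromination may also take place at C5 (para to the free hydroxyl, between the two MOM ethers) or twice, giving poor regiocontrol. The fallback lets symmetry fix the bromine position. It sets out from 5: monobromination (NBS, 1.0 equiv, MeCN, −30 °C) can give only one monobromide, 3-bromo-2,4,6-trihydroxybenzaldehyde F6. Bis-MOM protection (MOMCl, 2.1 equiv, i-Pr2NEt, CH2Cl2, 0 °C) should then leave free the hydroxyl that is both flanked by bromine and the formyl group and hydrogen-bonded, and comes back to the route at 7.

**Further compounds**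

F1 | step 11 | 3,5-bis(methoxymethoxy)-2-(3-methylbut-2-en-1-yl)benzaldehyde | COCOc1cc(C=O)c(CC=C(C)C)c(OCOC)c1
F2 | step 11 | racemic [3,5-bis(methoxymethoxy)-2-(3-methylbut-2-en-1-yl)phenyl]{3-ethenyl-4,6-bis(methoxymethoxy)-2-[(2-methylbut-3-en-2-yl)oxy]phenyl}methanol | COCOc1cc(OCOC)c(C=C)c(OC(C)(C)C=C)c1C(O)c1cc(OCOC)cc(OCOC)c1CC=C(C)C
F3 | step 11 | [3,5-bis(methoxymethoxy)-2-(3-methylbut-2-en-1-yl)phenyl]{3-ethenyl-4,6-bis(methoxymethoxy)-2-[(2-methylbut-3-en-2-yl)oxy]phenyl}methanone | COCOc1cc(OCOC)c(C=C)c(OC(C)(C)C=C)c1C(=O)c1cc(OCOC)cc(OCOC)c1CC=C(C)C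
F4 | step 8 | 3-bromo-4,6-bis(methoxymethoxy)-2-[(2-methylbut-3-yn-2-yl)oxy]benzaldehyde | COCOc1cc(OCOC)c(C=O)c(OC(C)(C)C#C)c1Br
F5 | step 8 | 3-bromo-4,6-bis(methoxymethoxy)-2-[(2-methylbut-3-en-2-yl)oxy]benzaldehyde | COCOc1cc(OCOC)c(C=O)c(OC(C)(C)C=C)c1Br
F6 | step 5 | 3-bromo-2,4,6-trihydroxybenzaldehyde | O=Cc1c(O)cc(O)c(Br)c1O
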